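Chain numbering used throughout: C-1 lactone C=O, C-3 carbinol, C-5 ring O–CH, C-6=C-7, C-8 H2, C-9 (OMe), C-10 H2, C-11 (OMe), C-12=C-13–Ph.

**Plan**
- Retrosynthesis: open the δ-lactone ring to a syn-3,5-diol held as an acetonide methyl ester and take the C-9 ether back to C–OH, then C–B; cut C-7–C-8 and C-9–C-10 together into an alkenyl bromide (C-1 to C-7), a vinyl unit (C-8, C-9) and a boronate (C-10 to C-13); cut C-10–C-11 to cinnamaldehyde and CH2(Bpin)2; cut C-4–C-5 to an ynal and an acetoacetate dienolate.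
- Enabling feature: C-8 is a CH2 between the C-6=C-7 E-alkene and the oxygenated C-9, whose other neighbour C-10 is again a CH2. This alkenyl–CH2–CH(O)–CH2 unit is the retron of a conjunctive cross-coupling of a vinylboron ate complex, and C-10, flanked by the two oxygenated carbons C-9 and C-11, maps onto the carbon of CH2(Bpin)2.
- Forward order: fragment A (alkenyl bromide, steps 1–5; the temporary 1,3-dioxane ring forms in step 3), fragment B (boronate, steps 6–7), three-component union (step 8), O-methylation (step 9), and the δ-lactone ring closed last (step 10).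
- Stereochemistry: C-5 by catalytic asymmetric vinylogous aldol, C-3 by 1,3-syn reduction, C-11 by copper-catalysed enantioselective borylmethyl addition, C-9 by the chiral palladium catalyst of the key step; the E-alkenes come from hydrozirconation and from cinnamaldehyde.

Key step: step 8

Assumption: in steps 1, 6 and 8 both antipodes of the chiral ligand are available; the antipode named is the one expected to give the drawn configuration, and the other is used if the sense of induction proves opposite.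

**Step 1**
Reactants: 1 3-(trimethylsilyl)prop-2-ynal; 2 1-methoxy-1,3-bis(trimethylsilyloxy)buta-1,3-diene (Chan's diene)
Product: 4 methyl (5R)-5-hydroxy-3-oxo-7-(trimethylsilyl)hept-6-ynoate, via bis-silyl aldol adduct 3 (not isolated)
Conditions: Ti(OiPr)4 (8 mol%), (R)-BINOL (8 mol%), 4 Å MS, THF, −78 °C → rt; then PPTS (cat.), MeOH, 0 °C
Reagents that add atoms: none
Why: Titanium–BINOL-catalysed vinylogous Mukaiyama aldol addition of the diene through its terminal carbon, in which the chiral Lewis acid shields one face of the ynal and so sets C-5 (R), followed by mild methanolysis of both silyl ethers of 3.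

**Step 2**
Reactants: 4 methyl (5R)-5-hydroxy-3-oxo-7-(trimethylsilyl)hept-6-ynoate
Product: 6 methyl (3S,5R)-3,5-dihydroxy-7-(trimethylsilyl)hept-6-ynoate, via diethylboron chelate 5 (not isolated)
Conditions: Et2BOMe, THF/MeOH (4:1), −78 °C; NaBH4, −78 °C; then MeOH co-evaporation
Reagents that add atoms: none
Why: Narasaka–Prasad reduction, in which the six-membered boron chelate 5 fixes the β-hydroxy ketone in a half-chair and external hydride is delivered axially, giving the 1,3-syn diol and setting C-3 (S).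

**Step 3**
Reactants: 6 methyl (3S,5R)-3,5-dihydroxy-7-(trimethylsilyl)hept-6-ynoate
Product: 7 methyl 2-[(4S,6R)-2,2-dimethyl-6-[(trimethylsilyl)ethynyl]-1,3-dioxan-4-yl]acetate
Conditions: Me2C(OMe)2, PPTS (cat.), CH2Cl2, rt
Reagents that add atoms: 2,2-dimethoxypropane, COC(C)(C)OC
Why: Acid-catalysed transketalisation (acetonide formation) ties the syn-diol into a chair 1,3-dioxane with both substituents equatorial and touches no stereocentre.

**Step 4**
Reactants: 7 methyl 2-[(4S,6R)-2,2-dimethyl-6-[(trimethylsilyl)ethynyl]-1,3-dioxan-4-yl]acetate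
Product: 8 methyl 2-[(4S,6R)-6-ethynyl-2,2-dimethyl-1,3-dioxan-4-yl]acetate
Conditions: K2CO3 (cat.), MeOH, 0 °C → rt
Reagents that add atoms: none
Why: Methoxide-mediated protodesilylation cleaves only the C(sp)–Si bond, and the methyl ester can only transesterify to itself in methanol.

**Step 5**
Reactants: 8 methyl 2-[(4S,6R)-6-ethynyl-2,2-dimethyl-1,3-dioxan-4-yl]acetate
Product: 10 methyl 2-[(4S,6R)-6-[(E)-2-bromoethenyl]-2,2-dimethyl-1,3-dioxan-4-yl]acetate, via alkenylzirconocene chloride 9 (not isolated)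
Conditions: Cp2Zr(H)Cl (1.3 equiv), THF, rt; then NBS, 0 °C
Reagents that add atoms: N-bromosuccinimide, BrN1C(=O)CCC1=O
Why: Hydrozirconation (Schwartz) adds Zr–H syn and anti-Markovnikov to the terminal alkyne faster than it reduces the ester, and bromodezirconation proceeds with retention to give the E-alkenyl bromide.

**Step 6**
Reactants: 11 (E)-cinnamaldehyde; 12 bis(4,4,5,5-tetramethyl-1,3,2-dioxaborolan-2-yl)methane
Product: 14 (2S,3E)-4-phenyl-1-(4,4,5,5-tetramethyl-1,3,2-dioxaborolan-2-yl)but-3-en-2-ol, via O-boryl adduct 13 (not isolated)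
Conditions: Cu(NCMe)4PF6 (5 mol%), (Sa,R,R)-BINOL-derived N,N-bis(1-phenylethyl)phosphoramidite (10 mol%), NaOtBu (20 mol%), THF, rt; aq. NH4Cl work-up
Reagents that add atoms: none
Why: Copper-catalysed enantioselective 1,2-addition of a 1,1-diborylalkane, in which alkoxide-triggered boron-to-copper transmetalation gives a (borylmethyl)copper–phosphoramidite species that adds to one carbonyl face and sets C-11 (S), the copper alkoxide turning over by boryl transfer from 12.

**Step 7**
Reactants: 14 (2S,3E)-4-phenyl-1-(4,4,5,5-tetramethyl-1,3,2-dioxaborolan-2-yl)but-3-en-2-ol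
Product: 15 2-[(2S,3E)-2-methoxy-4-phenylbut-3-en-1-yl]-4,4,5,5-tetramethyl-1,3,2-dioxaborolane
Conditions: Me3OBF4, 1,8-bis(dimethylamino)naphthalene, 4 Å MS, CH2Cl2, 0 °C → rt
Reagents that add atoms: trimethyloxonium tetrafluoroborate, C[O+](C)C.F[B-](F)(F)F
Why: Meerwein O-methylation of the neutral alcohol under a hindered amine buffer avoids the free alkoxide that would trigger boron–Wittig-type elimination and leaves the stereocentre untouched.

**Step 8**
Reactants: 15 2-[(2S,3E)-2-methoxy-4-phenylbut-3-en-1-yl]-4,4,5,5-tetramethyl-1,3,2-dioxaborolane; 16 vinylmagnesium bromide; 10 methyl 2-[(4S,6R)-6-[(E)-2-bromoethenyl]-2,2-dimethyl-1,3-dioxan-4-yl]acetate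
Product: 19 methyl 2-[(4S,6R)-6-[(1E,4R,6S,7E)-4-hydroxy-6-methoxy-8-phenylocta-1,7-dien-1-yl]-2,2-dimethyl-1,3-dioxan-4-yl]acetate, via vinylboron ate complex 17 (not isolated), via secondary boronate 18 (not isolated)
Conditions: 15 (1.2 equiv), 16 (1.2 equiv), THF, 0 °C → rt; NaOTf (2.4 equiv); then 10 (1.0 equiv), Pd(OAc)2 (2 mol%), (Sp,Sp)-MandyPhos [1,1′-bis[bis(4-methoxy-3,5-dimethylphenyl)phosphino]-2,2′-bis[(R)-α-(dimethylamino)benzyl]ferrocene] (2.4 mol%), THF, 40 °C; then NaBO3·4H2O, THF/H2O, rt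
Reagents that add atoms: sodium perborate tetrahydrate, [Na+].[O-]OB=O.O.O.O.O
Why: The vinyl Grignard reagent adds to boronate 15 to give the four-coordinate ate complex 17, and oxidative addition of 10 to zerovalent palladium gives a cationic alkenyl complex of divalent palladium (bromide being removed as NaBr) that binds the vinyl π-bond of 17. This π-activation induces 1,2-migration of the C-10 alkyl group from boron to C-9 anti to palladium while C-8 bonds to the metal, reductive elimination then forges C-7–C-8 with retention of the E geometry, and perborate converts C–B of 18 into C–OH with retention. The closest known reaction type is the palladium–MandyPhos-catalysed enantioselective conjunctive cross-coupling of vinylboron ate complexes with C(sp2) halides or triflates. No ring is closed. The new stereocentre C-9 (R) is controlled by the chiral bisphosphine, which selects the face of the vinyl group that palladium binds; C-11 sits on the migrating group two atoms from the reacting carbon and is not touched. The step needs the conjunctive pathway to win over direct vinyl transfer, β-hydride elimination and loss of methoxide from 17; the wide-bite-angle ligand and halide-free cationic palladium favour the metallate shift and fast reductive elimination, and methoxide is a poor leaving group from a four-coordinate borate (β-alkoxyethyl trifluoroborates are stable salts).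

**Step 9**
Reactants: 19 methyl 2-[(4S,6R)-6-[(1E,4R,6S,7E)-4-hydroxy-6-methoxy-8-phenylocta-1,7-dien-1-yl]-2,2-dimethyl-1,3-dioxan-4-yl]acetate
Product: 20 methyl 2-[(4S,6R)-6-[(1E,4R,6S,7E)-4,6-dimethoxy-8-phenylocta-1,7-dien-1-yl]-2,2-dimethyl-1,3-dioxan-4-yl]acetate
Conditions: Me3OBF4, 1,8-bis(dimethylamino)naphthalene, 4 Å MS, CH2Cl2, rt
Reagents that add atoms: trimethyloxonium tetrafluoroborate, C[O+](C)C.F[B-](F)(F)F
Why: Base-free Meerwein O-methylation of the secondary alcohol avoids enolisation of the β-alkoxy ester (which would open the dioxane by E1cB) and does not affect C-9.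

**Step 10**
Reactants: 20 methyl 2-[(4S,6R)-6-[(1E,4R,6S,7E)-4,6-dimethoxy-8-phenylocta-1,7-dien-1-yl]-2,2-dimethyl-1,3-dioxan-4-yl]acetate
Product: 22 (4S,6R)-6-[(1E,4R,6S,7E)-4,6-dimethoxy-8-phenylocta-1,7-dien-1-yl]-4-hydroxyoxan-2-one, via dihydroxy ester 21 (not isolated)
Conditions: CSA (cat.), MeOH, rt; then evaporation, CSA (cat.), CH2Cl2, rt
Reagents that add atoms: none
Why: Acid-catalysed acetonide methanolysis frees the syn-3,5-diol, and the C-5 hydroxyl then closes the δ-lactone by 6-exo-trig acyl substitution on the methyl ester (lactonisation), the mild acid being expected to leave the cinnamyl-type methyl ether and all stereocentres intact.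

**Compound list**
1 | 3-(trimethylsilyl)prop-2-ynal | C[Si](C)(C)C#CC=O | starting material
2 | 1-methoxy-1,3-bis(trimethylsilyloxy)buta-1,3-diene | COC(O[Si](C)(C)C)=CC(=C)O[Si](C)(C)C | starting material
3 | methyl (2Z,5R)-3,5-bis(trimethylsilyloxy)-7-(trimethylsilyl)hept-2-en-6-ynoate | COC(=O)/C=C(\O[Si](C)(C)C)C[C@@H](O[Si](C)(C)C)C#C[Si](C)(C)C | intermediate
4 | methyl (5R)-5-hydroxy-3-oxo-7-(trimethylsilyl)hept-6-ynoate | COC(=O)CC(=O)C[C@@H](O)C#C[Si](C)(C)C | intermediate
5 | diethylboron chelate of 4 (O-5 borinate, C-3 ketone oxygen bound to boron) | CC[B-]1(CC)O[C@@H](C#C[Si](C)(C)C)CC(CC(=O)OC)=[O+]1 | intermediate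
6 | methyl (3S,5R)-3,5-dihydroxy-7-(trimethylsilyl)hept-6-ynoate | COC(=O)C[C@@H](O)C[C@@H](O)C#C[Si](C)(C)C | intermediate
7 | methyl 2-[(4S,6R)-2,2-dimethyl-6-[(trimethylsilyl)ethynyl]-1,3-dioxan-4-yl]acetate | C[Si](C)(C)C#C[C@H]1C[C@@H](CC(=O)OC)OC(C)(C)O1 | intermediate
8 | methyl 2-[(4S,6R)-6-ethynyl-2,2-dimethyl-1,3-dioxan-4-yl]acetate | C#C[C@H]1C[C@@H](CC(=O)OC)OC(C)(C)O1 | intermediate
9 | chlorobis(cyclopentadienyl)[(E)-2-[(4R,6S)-6-(2-methoxy-2-oxoethyl)-2,2-dimethyl-1,3-dioxan-4-yl]ethenyl]zirconium | Cl[Zr](/C=C/[C@H]1C[C@@H](CC(=O)OC)OC(C)(C)O1)(C1C=CC=C1)C1C=CC=C1 | intermediate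
10 | methyl 2-[(4S,6R)-6-[(E)-2-bromoethenyl]-2,2-dimethyl-1,3-dioxan-4-yl]acetate | Br/C=C/[C@H]1C[C@@H](CC(=O)OC)OC(C)(C)O1 | intermediate
11 | (E)-cinnamaldehyde | O=C/C=C/c1ccccc1 | starting material
12 | bis(4,4,5,5-tetramethyl-1,3,2-dioxaborolan-2-yl)methane | CC1(C)OB(CB2OC(C)(C)C(C)(C)O2)OC1(C)C | starting material
13 | 2-{[(2S,3E)-4-phenyl-1-(4,4,5,5-tetramethyl-1,3,2-dioxaborolan-2-yl)but-3-en-2-yl]oxy}-4,4,5,5-tetramethyl-1,3,2-dioxaborolane | CC1(C)OB(O[C@@H](CB2OC(C)(C)C(C)(C)O2)/C=C/c2ccccc2)OC1(C)C | intermediate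
14 | (2S,3E)-4-phenyl-1-(4,4,5,5-tetramethyl-1,3,2-dioxaborolan-2-yl)but-3-en-2-ol | O[C@@H](CB1OC(C)(C)C(C)(C)O1)/C=C/c1ccccc1 | intermediate
15 | 2-[(2S,3E)-2-methoxy-4-phenylbut-3-en-1-yl]-4,4,5,5-tetramethyl-1,3,2-dioxaborolane | CO[C@@H](CB1OC(C)(C)C(C)(C)O1)/C=C/c1ccccc1 | intermediate
16 | vinylmagnesium bromide | C=C[Mg]Br | starting material
17 | sodium ethenyl[(2S,3E)-2-methoxy-4-phenylbut-3-en-1-yl](pinacolato)borate | [Na+].C=C[B-]1(C[C@@H](/C=C/c2ccccc2)OC)OC(C)(C)C(C)(C)O1 | intermediate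
18 | methyl 2-[(4S,6R)-6-[(1E,4R,6S,7E)-6-methoxy-8-phenyl-4-(4,4,5,5-tetramethyl-1,3,2-dioxaborolan-2-yl)octa-1,7-dien-1-yl]-2,2-dimethyl-1,3-dioxan-4-yl]acetate | CC1(C)OB(OC1(C)C)[C@H](C/C=C/[C@H]1C[C@@H](CC(=O)OC)OC(C)(C)O1)C[C@@H](/C=C/c1ccccc1)OC | intermediate
19 | methyl 2-[(4S,6R)-6-[(1E,4R,6S,7E)-4-hydroxy-6-methoxy-8-phenylocta-1,7-dien-1-yl]-2,2-dimethyl-1,3-dioxan-4-yl]acetate | O[C@H](C/C=C/[C@H]1C[C@@H](CC(=O)OC)OC(C)(C)O1)C[C@@H](/C=C/c1ccccc1)OC | intermediate
20 | methyl 2-[(4S,6R)-6-[(1E,4R,6S,7E)-4,6-dimethoxy-8-phenylocta-1,7-dien-1-yl]-2,2-dimethyl-1,3-dioxan-4-yl]acetate | CO[C@H](C/C=C/[C@H]1C[C@@H](CC(=O)OC)OC(C)(C)O1)C[C@@H](/C=C/c1ccccc1)OC | intermediate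
21 | methyl (3S,5R,6E,9R,11S,12E)-3,5-dihydroxy-9,11-dimethoxy-13-phenyltrideca-6,12-dienoate | CO[C@H](C/C=C/[C@H](O)C[C@H](O)CC(=O)OC)C[C@@H](/C=C/c1ccccc1)OC | intermediate
22 | (4S,6R)-6-[(1E,4R,6S,7E)-4,6-dimethoxy-8-phenylocta-1,7-dien-1-yl]-4-hydroxyoxan-2-one | CO[C@H](C/C=C/[C@H]1C[C@H](O)CC(=O)O1)C[C@@H](/C=C/c1ccccc1)OC | target

**Totals**
Total step count: 10. Longest linear sequence: 8 (steps 1–5, then 8–10).

**Steps most likely to fail**

1. Step 8. The four-coordinate borate 17 may lose methoxide (β-elimination) on warming, the vinyl group may transfer to palladium (plain cross-coupling) instead of undergoing the 1,2-shift, or catalyst control at C-9 may be weak. The fallback makes the same C-7–C-8 bond without any β-alkoxy borate. It sets out from 11: asymmetric allylation with (−)-B-allyldiisopinocampheylborane (Et2O, −78 °C; NaOH/H2O2 work-up) should give (1E,3S)-1-phenylhexa-1,5-dien-3-ol F1, and NaH/MeI its methyl ether [(1E,3S)-3-methoxyhexa-1,5-dien-1-yl]benzene F2. Enantioselective diboration of the terminal alkene (Pt(dba)3, TADDOL-derived phosphonite, B2pin2, THF, 60 °C) then gives the vicinal bis(boronate) 2,2′-[(2R,4S,5E)-4-methoxy-6-phenylhex-5-ene-1,2-diyl]bis(4,4,5,5-tetramethyl-1,3,2-dioxaborolane) F3. Suzuki–Miyaura coupling of its primary C–B bond with 10 (Pd(OAc)2, RuPhos, K3PO4, THF/H2O, 70 °C), which the neighbouring secondary boronate accelerates, comes back to the route at 18, which is oxidised to 19 as in step 8.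

2. Step 6. Enantiofacial discrimination by the small (borylmethyl)copper nucleophile may be poor. The fallback secures C-11 by resolution and sets out from 11 and 12: an achiral catalyst (CuCl, 1,2-bis(diphenylphosphino)ethane, NaOtBu cat., THF) gives, through racemic O-boryl adduct F4 hydrolysed on work-up, racemic (3E)-4-phenyl-1-(4,4,5,5-tetramethyl-1,3,2-dioxaborolan-2-yl)but-3-en-2-ol F5. Acylative kinetic resolution with a chiral amidine-based acyl-transfer catalyst ((iPrCO)2O, iPr2NEt, CHCl3, 0 °C; catalyst antipode chosen to acylate the R alcohol) converts the unwanted enantiomer into (2R,3E)-4-phenyl-1-(4,4,5,5-tetramethyl-1,3,2-dioxaborolan-2-yl)but-3-en-2-yl 2-methylpropanoate F6 and leaves the S alcohol, which is 14, where the route is rejoined.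

3. Step 1. The reactive, sterically small ynal may react through an unselective background pathway, eroding the enantiomeric purity at C-5. The fallback uses auxiliary control and sets out from 1: addition to the titanium enolate of N-acetyl-(4S)-4-benzyl-1,3-thiazolidine-2-thione (TiCl4, iPr2NEt, CH2Cl2, −78 °C; auxiliary antipode chosen for the 3R carbinol, diastereomers separable) gives (3R)-1-[(4S)-4-benzyl-2-thioxo-1,3-thiazolidin-3-yl]-3-hydroxy-5-(trimethylsilyl)pent-4-yn-1-one F7. Direct displacement of the auxiliary by the magnesium enolate of potassium methyl malonate (MgCl2, imidazole, THF, rt) with decarboxylation comes back to the route at 4.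

**Further compounds**
F1 | step 8 | (1E,3S)-1-phenylhexa-1,5-dien-3-ol | C=CC[C@H](O)/C=C/c1ccccc1
F2 | step 8 | [(1E,3S)-3-methoxyhexa-1,5-dien-1-yl]benzene | C=CC[C@H](OC)/C=C/c1ccccc1
F3 | step 8 | 2,2′-[(2R,4S,5E)-4-methoxy-6-phenylhex-5-ene-1,2-diyl]bis(4,4,5,5-tetramethyl-1,3,2-dioxaborolane) | CC1(C)OB(OC1(C)C)[C@H](CB1OC(C)(C)C(C)(C)O1)C[C@@H](/C=C/c1ccccc1)OC
F4 | step 6 | racemic 2-{[(3E)-4-phenyl-1-(4,4,5,5-tetramethyl-1,3,2-dioxaborolan-2-yl)but-3-en-2-yl]oxy}-4,4,5,5-tetramethyl-1,3,2-dioxaborolane | CC1(C)OB(OC(CB2OC(C)(C)C(C)(C)O2)/C=C/c2ccccc2)OC1(C)C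
F5 | step 6 | racemic (3E)-4-phenyl-1-(4,4,5,5-tetramethyl-1,3,2-dioxaborolan-2-yl)but-3-en-2-ol | OC(CB1OC(C)(C)C(C)(C)O1)/C=C/c1ccccc1
F6 | step 6 | (2R,3E)-4-phenyl-1-(4,4,5,5-tetramethyl-1,3,2-dioxaborolan-2-yl)but-3-en-2-yl 2-methylpropanoate | CC(C)C(=O)O[C@H](CB1OC(C)(C)C(C)(C)O1)/C=C/c1ccccc1
F7 | step 1 | (3R)-1-[(4S)-4-benzyl-2-thioxo-1,3-thiazolidin-3-yl]-3-hydroxy-5-(trimethylsilyl)pent-4-yn-1-one | S=C1SC[C@H](Cc2ccccc2)N1C(=O)C[C@@H](O)C#C[Si](C)(C)C
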